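**Retrosynthetic overview**

1. The route rests on the central 2,6-diaryl-3,7-dioxabicyclo[3.3.0]octane (C7, C8, C9 on the ring C side; C7', C8', C9' on the ring D side), whose two benzylic carbons carry different 4-O-(arylglycerol) syringyl rings. Cutting the C8–C8' bond and the C7–O bond opens both rings and leaves one acyclic ether 32: an aryl epoxy carbinol (ring D half) O-allylated by a cinnamyl unit (ring C half).
2. Ether 32 is divided at its allylic C–O bond into epoxy alcohol 31 (short arm) and cinnamyl bromide 22 (long arm); each already holds its complete, silyl-protected arylglycerol aryl ether chain.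
3. The C7–C8 bond of each arylglycerol unit (A, B and E) comes from an Evans syn aldol of an aryloxyacetyl oxazolidinone (3, or 16 enolised once as 17 for both syringyl aldols) with an aryl aldehyde (4 or 12). Unit B keeps the threo aldol array; units A and E are made erythro by Mitsunobu inversion at C7.
4. Ring order: the core has no ring before step 27. There the tetrahydrofuran containing C7' closes first (C8–C8' bond, radical) and the tetrahydrofuran containing C7 second (C7–O bond, polar), in one flask. Desilylation and debenzylation follow.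

Key step: step 27

Assumption: isoeugenol is used as its E isomer (the geometry is irrelevant after step 8), and 30 is carried as the mixture of both carbinol epimers.

Notation: TBS = tert-butyldimethylsilyl, Bn = benzyl. Rings: A (terminal guaiacyl, long arm), B (inner guaiacyl), C (syringyl, long arm), D (syringyl, short arm), E (terminal guaiacyl, short arm). Units A, B and E are the arylglycerols whose carbinol carbon C7 sits on ring A, B or E; C8 is the aryloxy-bearing carbon and C9 the CH2O carbon. Unlettered C7/C8/C9 and C7'/C8'/C9' are the furofuran carbons.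

**Route**

Step 1
Reactants: 1 isoeugenol; 2 (R)-4-benzyl-3-(chloroacetyl)oxazolidin-2-one
Product: 3 isoeugenyl oxyacetyl imide (R auxiliary)
Conditions: K2CO3, NaI (cat.), MeCN, rt
Reagents that add atoms: none
Why: Williamson-type SN2 alkylation of the phenoxide at the carbonyl-activated CH2Cl (iodide exchange in situ, Finkelstein) should be faster than attack at the imide carbonyls under carbonate in an aprotic solvent.

Step 2
Reactants: 3 isoeugenyl oxyacetyl imide; 4 O-benzylvanillin
Product: 6 syn aldol adduct of unit A, via boron enolate 5 (not isolated)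
Conditions: Bu2BOTf, Et3N, CH2Cl2, −78 to 0 °C; then 4, −78 to 0 °C; pH 7 buffer, MeOH, H2O2, 0 °C
Reagents that add atoms: none
Why: Evans syn aldol: soft enolisation gives the Z boron enolate 5, which adds to the aldehyde through a closed chair transition state on the face away from the auxiliary benzyl group, so the (R)-auxiliary sets C8 (2R in the imide) and C7 (3S) of unit A in the syn (threo) array.

Step 3
Reactants: 6 syn aldol adduct of unit A
Product: 7 threo (7S,8S) diol of unit A
Conditions: NaBH4, THF/H2O (4:1), 0 °C to rt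
Reagents that add atoms: none
Why: NaBH4 attacks the activated exocyclic imide carbonyl and reduces it to the primary alcohol (reductive removal of the Evans auxiliary) without touching C7, C8 or the propenyl group.

Step 4
Reactants: 7 threo diol of unit A
Product: 8 threo C9 mono-TBS ether
Conditions: TBSCl, imidazole, CH2Cl2, 0 °C
Reagents that add atoms: TBSCl, CC(C)(C)[Si](C)(C)Cl
Why: The primary C9 hydroxyl is silylated much faster than the hindered secondary benzylic C7 hydroxyl (selective silyl ether formation).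

Step 5
Reactants: 8 threo C9 mono-TBS ether
Product: 9 erythro (7R,8S) 4-nitrobenzoate of unit A
Conditions: 4-O2NC6H4CO2H, PPh3, DIAD, THF, 0 °C to rt
Reagents that add atoms: 4-nitrobenzoic acid, O=C(O)c1ccc(cc1)[N+](=O)[O-]
Why: Mitsunobu reaction: the C7 alkoxyphosphonium is displaced by 4-nitrobenzoate with inversion (C7 from S to R), which converts the threo into the erythro array, the acidic nucleophile and low temperature favouring SN2 over ionisation of the electron-rich benzylic centre.

Step 6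
Reactants: 9 erythro 4-nitrobenzoate of unit A
Product: 10 erythro C7 alcohol with C9 TBS ether
Conditions: K2CO3 (cat.), MeOH, 0 °C to rt
Reagents that add atoms: none
Why: Base-catalysed transesterification (methanolysis) removes the activated nitrobenzoate without affecting aryl ethers or the alkene, and a possible C9-to-C7 silyl shift is harmless because step 7 silylates the remaining hydroxyl.

Step 7
Reactants: 10 erythro C7 alcohol
Product: 11 erythro bis-TBS ether with propenyl group
Conditions: TBSOTf, 2,6-lutidine, CH2Cl2, 0 °C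
Reagents that add atoms: TBSOTf, CC(C)(C)[Si](C)(C)OS(=O)(=O)C(F)(F)F
Why: A silyl triflate with a hindered pyridine base should silylate the secondary benzylic alcohol quickly at 0 °C (silyl ether formation).

Step 8
Reactants: 11 erythro bis-TBS ether with propenyl group
Product: 12 erythro unit A aryl aldehyde
Conditions: OsO4 (2 mol %), NaIO4, 2,6-lutidine, dioxane/H2O (3:1), rt
Reagents that add atoms: OsO4, O=[Os](=O)(=O)=O (catalytic oxygen carrier); NaIO4, [Na+].[O-]I(=O)(=O)=O (stoichiometric oxygen source)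
Why: Lemieux–Johnson oxidation: OsO4 dihydroxylates the only alkene and periodate cleaves the glycol to the aryl aldehyde, with 2,6-lutidine suppressing over-oxidation and acid-induced loss of silyl groups.

Step 9
Reactants: 13 syringaldehyde
Product: 14 methyl (E)-sinapate
Conditions: Ph3P=CHCO2Me, toluene, 90 °C
Reagents that add atoms: methyl (triphenylphosphoranylidene)acetate, COC(=O)C=P(c1ccccc1)(c1ccccc1)c1ccccc1
Why: Wittig olefination with a stabilised ylide converts the aldehyde into the E enoate, which later serves as a masked aldehyde (short arm) or as the cinnamyl precursor (long arm).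

Step 10
Reactants: 14 methyl (E)-sinapate; 15 (S)-4-benzyl-3-(chloroacetyl)oxazolidin-2-one
Product: 16 sinapate oxyacetyl imide (S auxiliary)
Conditions: K2CO3, NaI (cat.), MeCN, rt to 40 °C
Reagents that add atoms: none
Why: Same Williamson-type SN2 alkylation as in step 1, the hindered 2,6-dimethoxyphenoxide reacting at the iodide-activated CH2 and not at a carbonyl.

Step 11
Reactants: 16 sinapate oxyacetyl imide
Product: 17 Z dibutylboron enolate of 16 as a cold CH2Cl2 stock solution
Conditions: Bu2BOTf (1.1 equiv), Et3N (1.3 equiv), CH2Cl2, −78 to 0 °C, recooled to −78 °C; solution divided by cannula into two portions and used at once in steps 12 and 17, which are run side by side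
Reagents that add atoms: dibutylboron triflate, CCCCB(CCCC)OS(=O)(=O)C(F)(F)F
Why: Soft enolisation: boron coordinates the imide carbonyl and triethylamine removes the acidified α-proton to give the Z boron enolate, the cinnamate having no enolisable proton, and one batch of this enolate, stable in cold CH2Cl2 under argon, serves both syringyl aldols.

Step 12
Reactants: 17 Z dibutylboron enolate of 16 (first portion of the solution from step 11); 12 erythro unit A aryl aldehyde
Product: 18 long-arm syn aldol adduct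
Conditions: 12 in CH2Cl2 added at −78 °C, then to 0 °C; pH 7 buffer, MeOH, H2O2, 0 °C
Reagents that add atoms: none
Why: Evans syn aldol: the Z boron enolate of the (S)-auxiliary adds to 12 through a closed chair transition state on the face away from the benzyl group, setting C8 (2S in the imide) and C7 (3R) of unit B directly in the required threo array, while the cinnamate and the remote stereocentres of 12 play no part.

Step 13
Reactants: 18 long-arm syn aldol adduct
Product: 19 long-arm threo (7R,8R) diol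
Conditions: NaBH4, THF/H2O (4:1), 0 °C
Reagents that add atoms: none
Why: NaBH4 reduces the activated imide carbonyl much faster than the conjugated methyl ester (chemoselective reductive removal of the auxiliary).

Step 14
Reactants: 19 long-arm threo diol
Product: 20 long-arm tetrakis-TBS methyl cinnamate
Conditions: TBSOTf (excess), 2,6-lutidine, CH2Cl2, −20 to 0 °C
Reagents that add atoms: TBSOTf, CC(C)(C)[Si](C)(C)OS(=O)(=O)C(F)(F)F
Why: Excess silyl triflate should silylate both the primary and the secondary benzylic hydroxyl of unit B (silyl ether formation), the enoate being inert.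

Step 15
Reactants: 20 long-arm tetrakis-TBS methyl cinnamate
Product: 21 long-arm cinnamyl alcohol
Conditions: iBu2AlH, CH2Cl2, −78 °C; aq. potassium sodium tartrate
Reagents that add atoms: none
Why: iBu2AlH reduces the enoate 1,2 to the allylic alcohol at low temperature and leaves silyl and benzyl ethers untouched.

Step 16
Reactants: 21 long-arm cinnamyl alcohol
Product: 22 long-arm cinnamyl bromide
Conditions: CBr4, PPh3, CH2Cl2, −20 to 0 °C; used at once
Reagents that add atoms: carbon tetrabromide, BrC(Br)(Br)Br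
Why: Appel reaction: the alkoxyphosphonium of the primary allylic alcohol is displaced by bromide under near-neutral conditions that spare the silyl ethers.

Step 17
Reactants: 17 Z dibutylboron enolate of 16 (second portion of the solution from step 11); 4 O-benzylvanillin
Product: 23 short-arm syn aldol adduct
Conditions: 4 in CH2Cl2 added at −78 °C, then to 0 °C; pH 7 buffer, MeOH, H2O2, 0 °C
Reagents that add atoms: none
Why: Evans syn aldol as in step 12, the (S)-auxiliary setting C8 (2S in the imide) and C7 (3R) of unit E syn through the same closed chair transition state.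

Step 18
Reactants: 23 short-arm syn aldol adduct
Product: 24 short-arm threo (7R,8R) diol
Conditions: NaBH4, THF/H2O (4:1), 0 °C
Reagents that add atoms: none
Why: Chemoselective reductive removal of the auxiliary by NaBH4 as in step 13, the methyl enoate being left intact.

Step 19
Reactants: 24 short-arm threo diol
Product: 25 short-arm threo C9 mono-TBS ether
Conditions: TBSCl, imidazole, CH2Cl2, 0 °C
Reagents that add atoms: TBSCl, CC(C)(C)[Si](C)(C)Cl
Why: Selective silylation of the primary hydroxyl over the hindered secondary benzylic one, as in step 4.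

Step 20
Reactants: 25 short-arm threo C9 mono-TBS ether
Product: 26 short-arm erythro (7S,8R) 4-nitrobenzoate
Conditions: 4-O2NC6H4CO2H, PPh3, DIAD, THF, 0 °C to rt
Reagents that add atoms: 4-nitrobenzoic acid, O=C(O)c1ccc(cc1)[N+](=O)[O-]
Why: Mitsunobu reaction with inversion at C7 (R to S) converts the threo into the erythro array of unit E, the enoate not interfering because PPh3 is consumed by DIAD first.

Step 21
Reactants: 26 short-arm erythro 4-nitrobenzoate
Product: 27 short-arm erythro C7 alcohol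
Conditions: K2CO3 (cat.), MeOH, 0 °C to rt
Reagents that add atoms: none
Why: Methanolysis removes the nitrobenzoate, the methyl enoate only exchanging with methanol itself and a silyl shift again being of no consequence.

Step 22
Reactants: 27 short-arm erythro C7 alcohol
Product: 28 short-arm erythro bis-TBS methyl cinnamate
Conditions: TBSOTf, 2,6-lutidine, CH2Cl2, 0 °C
Reagents that add atoms: TBSOTf, CC(C)(C)[Si](C)(C)OS(=O)(=O)C(F)(F)F
Why: Silyl triflate silylation of the secondary benzylic alcohol, as in step 7.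

Step 23
Reactants: 28 short-arm erythro bis-TBS methyl cinnamate
Product: 29 short-arm ring D aldehyde
Conditions: OsO4 (2 mol %), NaIO4, 2,6-lutidine, dioxane/H2O (3:1), rt
Reagents that add atoms: OsO4, O=[Os](=O)(=O)=O (catalytic oxygen carrier); NaIO4, [Na+].[O-]I(=O)(=O)=O (stoichiometric oxygen source)
Why: Lemieux–Johnson oxidation cleaves the cinnamate C=C, the only alkene present, and unmasks the ring D aldehyde.

Step 24
Reactants: 29 short-arm ring D aldehyde
Product: 30 short-arm aryl vinyl carbinol (both carbinol epimers)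
Conditions: CH2=CHMgBr, THF, −78 to 0 °C
Reagents that add atoms: vinylmagnesium bromide, C=C[Mg]Br
Why: Grignard 1,2-addition to the aryl aldehyde; no control from the remote stereocentres is expected, so both carbinol epimers should form and are differentiated in step 25.

Step 25
Reactants: 30 short-arm aryl vinyl carbinol
Product: 31 short-arm erythro epoxy alcohol
Conditions: Ti(OiPr)4 (30 mol %), L-(+)-diisopropyl tartrate (36 mol %), tBuOOH (0.6 equiv), 4 Å molecular sieves, CH2Cl2, −20 °C
Reagents that add atoms: tert-butyl hydroperoxide, CC(C)(C)OO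
Why: Sharpless asymmetric epoxidation used as a kinetic resolution: the titanium L-(+)-tartrate catalyst should epoxidise the epimer with the (R)-configured carbinol much faster and give the erythro epoxy alcohol (carbinol S by changed CIP ranking, oxirane carbon R), while the (S)-carbinol epimer stays an allylic alcohol and is removed by chromatography.

Step 26
Reactants: 31 short-arm erythro epoxy alcohol; 22 long-arm cinnamyl bromide
Product: 32 epoxy cinnamyl ether
Conditions: NaH, Bu4NI (cat.), THF/DMF, −20 to 0 °C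
Reagents that add atoms: none
Why: Williamson ether synthesis: the sodium alkoxide of the secondary carbinol is alkylated SN2 by the reactive cinnamyl bromide, the low temperature and aprotic medium keeping Payne rearrangement of the epoxy alkoxide slow and leaving C7' untouched.

Step 27
Reactants: 32 epoxy cinnamyl ether
Product: 35 hexakis-TBS dibenzyl furofuran tetramer, via bis-titanated tetrahydrofuran 33 (not isolated), via benzylic iodide 34 (not isolated)
Conditions: Cp2TiCl2 (2.5 equiv), Zn dust, THF, rt, solution decanted from Zn; slow addition of 32, rt; then I2 (1.3 equiv), rt to 50 °C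
Reagents that add atoms: none
Why: Cp2TiCl (trivalent titanium, made from Cp2TiCl2 and Zn) opens the oxirane by single-electron transfer to the secondary radical at C8' with a titanium alkoxide on C9'; this radical adds 5-exo-trig to the cinnamyl carbon C8 (forming C8–C8' and the ring O–C7'–C8'–C8–C9) and leaves a benzylic radical at C7 that a second Cp2TiCl captures as the benzyltitanium 33. Iodine converts 33 into the benzylic iodide 34, whose C7–I bond ionises easily next to the 4-alkoxy-3,5-dimethoxyphenyl ring, and the C9' titanium alkoxide then closes the second ring 5-exo onto C7 (ring C7–C8–C8'–C9'–O). The closest known reaction type is the Cp2TiCl-mediated epoxide-opening radical cyclisation of 1-aryl-2,3-epoxypropyl cinnamyl ethers with iodine work-up, which gives exo,exo-2,6-diaryl furofurans. C7' is untouched (S in 32, R in 35 only through changed CIP ranking) and controls the rest: in the chair-like transition state of the 5-hexenyl-type closure its aryl group sits pseudo-equatorial, placing C9' trans to ring D and the C7 side chain cis to C9', so C8' and C8 should both emerge S and the bicycle cis-fused, and C7 becomes R because the alkoxide closes on the planar benzylic centre with ring C on the convex exo face. The step needs diastereoselection (2,3-trans and 3,4-cis in the radical closure, exo aryl in the polar closure) and chemoselection, which rest on the absence of any free hydroxyl or reducible group (only silyl, benzyl and methyl ethers), on the fast addition to a styrene-type acceptor that outruns deoxygenation of the epoxide, and on slow addition of 32 to excess Cp2TiCl. The configuration of the oxirane carbon is lost at the radical stage and has no influence.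

Step 28
Reactants: 35 hexakis-TBS dibenzyl furofuran tetramer
Product: 36 dibenzyl ether of the target
Conditions: Bu4NF, AcOH, THF, rt to 40 °C
Reagents that add atoms: none
Why: Fluoride cleaves all six silyl ethers through Si–F bond formation, acetic acid buffering the alkoxides so that the aryl ether chains and benzyl ethers survive.

Step 29
Reactants: 36 dibenzyl ether of the target
Product: 37 target CNP0316493.1
Conditions: H2 (1 atm), 10% Pd/C, EtOAc/MeOH, rt, stopped at full debenzylation
Reagents that add atoms: none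
Why: Catalytic hydrogenolysis cleaves the two phenolic benzyl ethers much faster than the benzylic C–O bonds of the furofuran and of the secondary benzylic alcohols under neutral conditions at 1 atm.

**Compound list**

1 | isoeugenol, (E)-2-methoxy-4-(prop-1-enyl)phenol | COc1cc(/C=C/C)ccc1O | starting material
2 | (R)-4-benzyl-3-(chloroacetyl)oxazolidin-2-one | O=C(CCl)N1[C@H](Cc2ccccc2)COC1=O | starting material
3 | (R)-4-benzyl-3-{[2-methoxy-4-((E)-prop-1-enyl)phenoxy]acetyl}oxazolidin-2-one | COc1cc(/C=C/C)ccc1OCC(=O)N1[C@H](Cc2ccccc2)COC1=O | intermediate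
4 | O-benzylvanillin, 4-benzyloxy-3-methoxybenzaldehyde | COc1cc(C=O)ccc1OCc1ccccc1 | starting material
5 | Z dibutylboron enolate of 3 (formed in the flask, not isolated) | COc1cc(/C=C/C)ccc1O/C=C(\OB(CCCC)CCCC)N1[C@H](Cc2ccccc2)COC1=O | intermediate
6 | (R)-4-benzyl-3-[(2R,3S)-3-(4-benzyloxy-3-methoxyphenyl)-3-hydroxy-2-(2-methoxy-4-((E)-prop-1-enyl)phenoxy)propanoyl]oxazolidin-2-one | COc1cc([C@H](O)[C@H](C(=O)N3[C@H](Cc4ccccc4)COC3=O)Oc2ccc(/C=C/C)cc2OC)ccc1OCc1ccccc1 | intermediate
7 | (1S,2S)-1-(4-benzyloxy-3-methoxyphenyl)-2-[2-methoxy-4-((E)-prop-1-enyl)phenoxy]propane-1,3-diol (threo) | COc1cc([C@H](O)[C@H](CO)Oc2ccc(/C=C/C)cc2OC)ccc1OCc1ccccc1 | intermediate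
8 | (1S,2S)-1-(4-benzyloxy-3-methoxyphenyl)-3-(TBS-oxy)-2-[2-methoxy-4-((E)-prop-1-enyl)phenoxy]propan-1-ol | COc1cc([C@H](O)[C@H](CO[Si](C)(C)C(C)(C)C)Oc2ccc(/C=C/C)cc2OC)ccc1OCc1ccccc1 | intermediate
9 | (1R,2S)-1-(4-benzyloxy-3-methoxyphenyl)-3-(TBS-oxy)-2-[2-methoxy-4-((E)-prop-1-enyl)phenoxy]propyl 4-nitrobenzoate | COc1cc([C@@H](OC(=O)c3ccc(cc3)[N+](=O)[O-])[C@H](CO[Si](C)(C)C(C)(C)C)Oc2ccc(/C=C/C)cc2OC)ccc1OCc1ccccc1 | intermediate
10 | (1R,2S)-1-(4-benzyloxy-3-methoxyphenyl)-3-(TBS-oxy)-2-[2-methoxy-4-((E)-prop-1-enyl)phenoxy]propan-1-ol (erythro) | COc1cc([C@@H](O)[C@H](CO[Si](C)(C)C(C)(C)C)Oc2ccc(/C=C/C)cc2OC)ccc1OCc1ccccc1 | intermediate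
11 | (1R,2S)-1-(4-benzyloxy-3-methoxyphenyl)-1,3-bis(TBS-oxy)-2-[2-methoxy-4-((E)-prop-1-enyl)phenoxy]propane | COc1cc([C@@H](O[Si](C)(C)C(C)(C)C)[C@H](CO[Si](C)(C)C(C)(C)C)Oc2ccc(/C=C/C)cc2OC)ccc1OCc1ccccc1 | intermediate
12 | 4-{[(1R,2S)-1-(4-benzyloxy-3-methoxyphenyl)-1,3-bis(TBS-oxy)propan-2-yl]oxy}-3-methoxybenzaldehyde | COc1cc([C@@H](O[Si](C)(C)C(C)(C)C)[C@H](CO[Si](C)(C)C(C)(C)C)Oc2ccc(C=O)cc2OC)ccc1OCc1ccccc1 | intermediate
13 | syringaldehyde, 4-hydroxy-3,5-dimethoxybenzaldehyde | COc1cc(C=O)cc(OC)c1O | starting material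
14 | methyl (E)-sinapate | COC(=O)/C=C/c1cc(OC)c(O)c(OC)c1 | intermediate
15 | (S)-4-benzyl-3-(chloroacetyl)oxazolidin-2-one | O=C(CCl)N1[C@@H](Cc2ccccc2)COC1=O | starting material
16 | methyl (E)-3-{4-[2-((S)-4-benzyl-2-oxooxazolidin-3-yl)-2-oxoethoxy]-3,5-dimethoxyphenyl}acrylate | COC(=O)/C=C/c1cc(OC)c(OCC(=O)N2[C@@H](Cc3ccccc3)COC2=O)c(OC)c1 | intermediate
17 | Z dibutylboron enolate of 16 (prepared once as a cold CH2Cl2 solution, divided and used directly in steps 12 and 17) | COC(=O)/C=C/c1cc(OC)c(O/C=C(\OB(CCCC)CCCC)N2[C@@H](Cc3ccccc3)COC2=O)c(OC)c1 | intermediate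
18 | long-arm aldol adduct: (S)-4-benzyl-3-[(2S,3R)-3-hydroxy-2-{2,6-dimethoxy-4-[(E)-3-methoxy-3-oxoprop-1-enyl]phenoxy}-3-(ring B aryl)propanoyl]oxazolidin-2-one, ring B aryl being the aryl group of 12 | COc1cc([C@@H](O[Si](C)(C)C(C)(C)C)[C@H](CO[Si](C)(C)C(C)(C)C)Oc2ccc([C@@H](O)[C@@H](C(=O)N3[C@@H](Cc4ccccc4)COC3=O)Oc3c(OC)cc(/C=C/C(=O)OC)cc3OC)cc2OC)ccc1OCc1ccccc1 | intermediate
19 | long-arm diol: methyl (E)-sinapate whose phenol oxygen carries C2 of a (1R,2R)-1-(ring B aryl)-1,3-dihydroxypropan-2-yl group (threo unit B; unit A as in 12) | COc1cc([C@@H](O[Si](C)(C)C(C)(C)C)[C@H](CO[Si](C)(C)C(C)(C)C)Oc2ccc([C@@H](O)[C@@H](CO)Oc3c(OC)cc(/C=C/C(=O)OC)cc3OC)cc2OC)ccc1OCc1ccccc1 | intermediate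
20 | bis-TBS ether of 19 (four TBS groups; unit A 7R,8S, unit B 7R,8R) | COc1cc([C@@H](O[Si](C)(C)C(C)(C)C)[C@H](CO[Si](C)(C)C(C)(C)C)Oc2ccc([C@@H](O[Si](C)(C)C(C)(C)C)[C@@H](CO[Si](C)(C)C(C)(C)C)Oc3c(OC)cc(/C=C/C(=O)OC)cc3OC)cc2OC)ccc1OCc1ccccc1 | intermediate
21 | long-arm (E)-cinnamyl alcohol (CO2Me of 20 reduced to CH2OH) | COc1cc([C@@H](O[Si](C)(C)C(C)(C)C)[C@H](CO[Si](C)(C)C(C)(C)C)Oc2ccc([C@@H](O[Si](C)(C)C(C)(C)C)[C@@H](CO[Si](C)(C)C(C)(C)C)Oc3c(OC)cc(/C=C/CO)cc3OC)cc2OC)ccc1OCc1ccccc1 | intermediate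
22 | long-arm (E)-cinnamyl bromide (CH2OH of 21 replaced by CH2Br) | COc1cc([C@@H](O[Si](C)(C)C(C)(C)C)[C@H](CO[Si](C)(C)C(C)(C)C)Oc2ccc([C@@H](O[Si](C)(C)C(C)(C)C)[C@@H](CO[Si](C)(C)C(C)(C)C)Oc3c(OC)cc(/C=C/CBr)cc3OC)cc2OC)ccc1OCc1ccccc1 | intermediate
23 | (S)-4-benzyl-3-[(2S,3R)-3-(4-benzyloxy-3-methoxyphenyl)-3-hydroxy-2-{2,6-dimethoxy-4-[(E)-3-methoxy-3-oxoprop-1-enyl]phenoxy}propanoyl]oxazolidin-2-one | COC(=O)/C=C/c1cc(OC)c(O[C@H](C(=O)N2[C@@H](Cc3ccccc3)COC2=O)[C@H](O)c2ccc(OCc3ccccc3)c(OC)c2)c(OC)c1 | intermediate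
24 | methyl (E)-3-{4-[(1R,2R)-1-(4-benzyloxy-3-methoxyphenyl)-1,3-dihydroxypropan-2-yl]oxy-3,5-dimethoxyphenyl}acrylate (threo) | COC(=O)/C=C/c1cc(OC)c(O[C@H](CO)[C@H](O)c2ccc(OCc3ccccc3)c(OC)c2)c(OC)c1 | intermediate
25 | methyl (E)-3-{4-[(1R,2R)-1-(4-benzyloxy-3-methoxyphenyl)-1-hydroxy-3-(TBS-oxy)propan-2-yl]oxy-3,5-dimethoxyphenyl}acrylate | COC(=O)/C=C/c1cc(OC)c(O[C@H](CO[Si](C)(C)C(C)(C)C)[C@H](O)c2ccc(OCc3ccccc3)c(OC)c2)c(OC)c1 | intermediate
26 | methyl (E)-3-{4-[(1S,2R)-1-(4-benzyloxy-3-methoxyphenyl)-1-(4-nitrobenzoyloxy)-3-(TBS-oxy)propan-2-yl]oxy-3,5-dimethoxyphenyl}acrylate | COC(=O)/C=C/c1cc(OC)c(O[C@H](CO[Si](C)(C)C(C)(C)C)[C@@H](OC(=O)c2ccc(cc2)[N+](=O)[O-])c2ccc(OCc3ccccc3)c(OC)c2)c(OC)c1 | intermediate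
27 | methyl (E)-3-{4-[(1S,2R)-1-(4-benzyloxy-3-methoxyphenyl)-1-hydroxy-3-(TBS-oxy)propan-2-yl]oxy-3,5-dimethoxyphenyl}acrylate (erythro) | COC(=O)/C=C/c1cc(OC)c(O[C@H](CO[Si](C)(C)C(C)(C)C)[C@@H](O)c2ccc(OCc3ccccc3)c(OC)c2)c(OC)c1 | intermediate
28 | methyl (E)-3-{4-[(1S,2R)-1-(4-benzyloxy-3-methoxyphenyl)-1,3-bis(TBS-oxy)propan-2-yl]oxy-3,5-dimethoxyphenyl}acrylate | COC(=O)/C=C/c1cc(OC)c(O[C@H](CO[Si](C)(C)C(C)(C)C)[C@@H](O[Si](C)(C)C(C)(C)C)c2ccc(OCc3ccccc3)c(OC)c2)c(OC)c1 | intermediate
29 | 4-{[(1S,2R)-1-(4-benzyloxy-3-methoxyphenyl)-1,3-bis(TBS-oxy)propan-2-yl]oxy}-3,5-dimethoxybenzaldehyde | O=Cc1cc(OC)c(O[C@H](CO[Si](C)(C)C(C)(C)C)[C@@H](O[Si](C)(C)C(C)(C)C)c2ccc(OCc3ccccc3)c(OC)c2)c(OC)c1 | intermediate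
30 | 1-{4-[(1S,2R)-1-(4-benzyloxy-3-methoxyphenyl)-1,3-bis(TBS-oxy)propan-2-yl]oxy-3,5-dimethoxyphenyl}prop-2-en-1-ol, both epimers at the new carbinol | C=CC(O)c1cc(OC)c(O[C@H](CO[Si](C)(C)C(C)(C)C)[C@@H](O[Si](C)(C)C(C)(C)C)c2ccc(OCc3ccccc3)c(OC)c2)c(OC)c1 | intermediate
31 | (S)-{4-[(1S,2R)-1-(4-benzyloxy-3-methoxyphenyl)-1,3-bis(TBS-oxy)propan-2-yl]oxy-3,5-dimethoxyphenyl}[(R)-oxiran-2-yl]methanol | O[C@H]([C@H]1CO1)c1cc(OC)c(O[C@H](CO[Si](C)(C)C(C)(C)C)[C@@H](O[Si](C)(C)C(C)(C)C)c2ccc(OCc3ccccc3)c(OC)c2)c(OC)c1 | intermediate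
32 | epoxy cinnamyl ether: the carbinol oxygen of 31 (carbinol S, oxirane R) bonded to the allylic CH2 of the (E)-cinnamyl group of 22 | COc1cc([C@@H](O[Si](C)(C)C(C)(C)C)[C@H](CO[Si](C)(C)C(C)(C)C)Oc2ccc([C@@H](O[Si](C)(C)C(C)(C)C)[C@@H](CO[Si](C)(C)C(C)(C)C)Oc3c(OC)cc(/C=C/CO[C@H]([C@H]4CO4)c4cc(OC)c(O[C@H](CO[Si](C)(C)C(C)(C)C)[C@@H](O[Si](C)(C)C(C)(C)C)c5ccc(OCc6ccccc6)c(OC)c5)c(OC)c4)cc3OC)cc2OC)ccc1OCc1ccccc1 | intermediate
33 | bis-titanated tetrahydrofuran (formed in the flask, not isolated): ring O–C7'–C8'–C8–C9 with ring D aryl on C7', CH2O–TiClCp2 on C8' and CH(TiClCp2)(ring C aryl) on C8; C7', C8', C8 configured as in 35, C7 undefined | COc1cc([C@@H](O[Si](C)(C)C(C)(C)C)[C@H](CO[Si](C)(C)C(C)(C)C)Oc2ccc([C@@H](O[Si](C)(C)C(C)(C)C)[C@@H](CO[Si](C)(C)C(C)(C)C)Oc3c(OC)cc(C([Ti](Cl)(C%11C=CC=C%11)C%12C=CC=C%12)[C@@H]4CO[C@@H](c5cc(OC)c(O[C@H](CO[Si](C)(C)C(C)(C)C)[C@@H](O[Si](C)(C)C(C)(C)C)c6ccc(OCc7ccccc7)c(OC)c6)c(OC)c5)[C@@H]4CO[Ti](Cl)(C%11C=CC=C%11)C%12C=CC=C%12)cc3OC)cc2OC)ccc1OCc1ccccc1 | intermediate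
34 | benzylic iodide (formed in the flask, not isolated): as 33 with iodine in place of titanium on C7 | COc1cc([C@@H](O[Si](C)(C)C(C)(C)C)[C@H](CO[Si](C)(C)C(C)(C)C)Oc2ccc([C@@H](O[Si](C)(C)C(C)(C)C)[C@@H](CO[Si](C)(C)C(C)(C)C)Oc3c(OC)cc(C(I)[C@@H]4CO[C@@H](c5cc(OC)c(O[C@H](CO[Si](C)(C)C(C)(C)C)[C@@H](O[Si](C)(C)C(C)(C)C)c6ccc(OCc7ccccc7)c(OC)c6)c(OC)c5)[C@@H]4CO[Ti](Cl)(C%11C=CC=C%11)C%12C=CC=C%12)cc3OC)cc2OC)ccc1OCc1ccccc1 | intermediate
35 | protected tetramer: (7R,8S,7'R,8'S)-2,6-diaryl-3,7-dioxabicyclo[3.3.0]octane with ring C (long arm, units A and B) on C7 and ring D (short arm, unit E) on C7', six TBS ethers, two phenolic benzyl ethers | COc1cc([C@@H](O[Si](C)(C)C(C)(C)C)[C@H](CO[Si](C)(C)C(C)(C)C)Oc2ccc([C@@H](O[Si](C)(C)C(C)(C)C)[C@@H](CO[Si](C)(C)C(C)(C)C)Oc3c(OC)cc([C@@H]4OC[C@@H]5[C@H]4CO[C@H]5c4cc(OC)c(O[C@H](CO[Si](C)(C)C(C)(C)C)[C@@H](O[Si](C)(C)C(C)(C)C)c5ccc(OCc6ccccc6)c(OC)c5)c(OC)c4)cc3OC)cc2OC)ccc1OCc1ccccc1 | intermediate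
36 | dibenzyl ether of the target (all six aliphatic hydroxyls free, both terminal phenols as benzyl ethers) | COc1cc([C@@H](O)[C@H](CO)Oc2ccc([C@@H](O)[C@@H](CO)Oc3c(OC)cc([C@@H]4OC[C@@H]5[C@H]4CO[C@H]5c4cc(OC)c(O[C@H](CO)[C@@H](O)c5ccc(OCc6ccccc6)c(OC)c5)c(OC)c4)cc3OC)cc2OC)ccc1OCc1ccccc1 | intermediate
37 | CNP0316493.1 (unit A 7R,8S; unit B 7R,8R; furofuran 7R,8S,7'R,8'S; unit E 7S,8R) | COc1cc([C@@H](O)[C@H](CO)Oc2ccc([C@@H](O)[C@@H](CO)Oc3c(OC)cc([C@@H]4OC[C@@H]5[C@H]4CO[C@H]5c4cc(OC)c(O[C@H](CO)[C@@H](O)c5ccc(O)c(OC)c5)c(OC)c4)cc3OC)cc2OC)ccc1O | target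

**Step count and risks**

Total step count: 29. Longest linear sequence: 17 steps (steps 1–8, 12–16, 26–29).

Steps most likely to fail:

Step 27. The benzylic C7 radical or its titanium derivative may be quenched by hydrogen or lose a β-hydrogen before it is iodinated, the epoxide may be deoxygenated to an allylic ether before the radical cyclises, or the polar closure may show weak exo preference. The fallback separates the radical and polar stages. Setting out from 32, the Cp2TiCl cyclisation is run alone and quenched with aqueous NaH2PO4 to give the monocyclic 2-aryl-3-(hydroxymethyl)-4-benzyltetrahydrofuran F1, in which C7 is a CH2 group. The second ring is then closed in a separate oxidative step with DDQ (CH2Cl2, pH 7 buffer, 0 °C): hydride abstraction from the 4-alkoxy-3,5-dimethoxybenzyl CH2 gives a benzylic cation that the C9' hydroxyl captures from the exo face. This returns to the route at 35. The site selectivity of the hydride abstraction (C7 against the C7'–H ether position) would have to be checked on a model first.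

Step 26. The epoxy alkoxide may undergo Payne rearrangement, and the electron-rich cinnamyl bromide may ionise, decompose or be attacked SN2' before the ether forms. The fallback avoids both the alkoxide and the bromide. Setting out from 21 (step 16 is skipped), Cl3CCN with catalytic DBU in CH2Cl2 at 0 °C should give the cinnamyl trichloroacetimidate F2. F2 is coupled with epoxy alcohol 31 under catalytic acid (TMSOTf or camphorsulfonic acid, CH2Cl2, −40 °C), the conjugated linear ether being the expected product of the allyl cation. This returns to the route at 32.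

Step 20. The C7 alkoxyphosphonium at the electron-rich benzylic carbon, flanked by the hindered 2,6-dimethoxyphenoxy group, may ionise, so substitution loses stereospecificity or elimination takes over. The fallback replaces inversion by oxidation and reduction. Setting out from 25, Dess–Martin periodinane (CH2Cl2, NaHCO3, 0 °C) should give the α-aryloxy ketone F3 without epimerising C8. Reduction with Zn(BH4)2 in Et2O at −30 °C, with hydride delivered through the chelate between the carbonyl and the α-aryloxy oxygen, is expected to favour the erythro alcohol. This returns to the route at 27, and steps 20 and 21 are skipped.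

Further compounds
F1 | step 27 | monocyclic tetrahydrofuran alcohol: ring O–C7'–C8'–C8–C9 with ring D aryl on C7' (R), CH2OH on C8' (S) and the ring C benzyl CH2 on C8 (S), all silyl and benzyl ethers retained | COc1cc([C@@H](O[Si](C)(C)C(C)(C)C)[C@H](CO[Si](C)(C)C(C)(C)C)Oc2ccc([C@@H](O[Si](C)(C)C(C)(C)C)[C@@H](CO[Si](C)(C)C(C)(C)C)Oc3c(OC)cc(C[C@@H]4CO[C@@H](c5cc(OC)c(O[C@H](CO[Si](C)(C)C(C)(C)C)[C@@H](O[Si](C)(C)C(C)(C)C)c6ccc(OCc7ccccc7)c(OC)c6)c(OC)c5)[C@@H]4CO)cc3OC)cc2OC)ccc1OCc1ccccc1
F2 | step 26 | long-arm (E)-cinnamyl 2,2,2-trichloroacetimidate (O-imidate of 21) | COc1cc([C@@H](O[Si](C)(C)C(C)(C)C)[C@H](CO[Si](C)(C)C(C)(C)C)Oc2ccc([C@@H](O[Si](C)(C)C(C)(C)C)[C@@H](CO[Si](C)(C)C(C)(C)C)Oc3c(OC)cc(/C=C/COC(=N)C(Cl)(Cl)Cl)cc3OC)cc2OC)ccc1OCc1ccccc1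
F3 | step 20 | methyl (E)-3-{4-[(2R)-1-(4-benzyloxy-3-methoxyphenyl)-1-oxo-3-(TBS-oxy)propan-2-yl]oxy-3,5-dimethoxyphenyl}acrylate | COC(=O)/C=C/c1cc(OC)c(O[C@H](CO[Si](C)(C)C(C)(C)C)C(=O)c2ccc(OCc3ccccc3)c(OC)c2)c(OC)c1
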